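**Retrosynthetic overview**
1. C8–O bond (last): the 7,8-catechol of ring A comes from the 8-H isoflavone by site-selective ortho-oxygenation of the 7-phenoxide with a diacyl peroxide (proposed new step).
2. O1–C2 bond (ring C): the ortho-phenol oxygen closes onto a one-carbon unit from DMF, in the same pot as the C4–C4a Friedel–Crafts acylation that joins 4-methoxyresorcinol (ring A) to the ring B arylacetic acid.
3. Ring B aryl C–O bond: copper-catalysed hydroxylation of an aryl iodide; the iodide and the 4-OMe come from homovanillic acid by ortho-iodination and methylation.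
4. Ring order: rings A and B are bought as benzene rings; ring C (the pyranone) is the only ring formed, in step 4.

Assumption: the target has no stereocentre and no stereogenic double bond, so the structure as drawn is the single compound to be made and no stereocontrol is needed.

**Step 1**
Reactants: 1 2-(4-hydroxy-3-methoxyphenyl)acetic acid (homovanillic acid)
Product: 2 2-(4-hydroxy-3-iodo-5-methoxyphenyl)acetic acid
Conditions: I2 (1.05 equiv), KI, NaHCO3 (2.5 equiv), H2O, rt, 16 h; then aq. HCl
Reagents that add atoms: iodine, II
Why: Electrophilic aromatic iodination through the phenoxide goes ortho to the oxygen; the para position carries the side chain and the other ortho position the methoxy group, so only C5 can react, as in the classical iodination of vanillin to 5-iodovanillin.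

**Step 2**
Reactants: 2 2-(4-hydroxy-3-iodo-5-methoxyphenyl)acetic acid
Product: 3 methyl 2-(3-iodo-4,5-dimethoxyphenyl)acetate
Conditions: MeI (3 equiv), K2CO3 (3 equiv), DMF, 40 °C
Reagents that add atoms: iodomethane, CI
Why: Williamson ether synthesis together with carboxylate O-alkylation methylates the phenol and the acid, which fixes the 4-OMe before the neighbouring oxygen is introduced, so the 3-OH/4-OMe pattern of ring B is unambiguous.

**Step 3**
Reactants: 3 methyl 2-(3-iodo-4,5-dimethoxyphenyl)acetate
Product: 4 2-(3-hydroxy-4,5-dimethoxyphenyl)acetic acid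
Conditions: CuI (10 mol%), 1,10-phenanthroline (20 mol%), KOH (6 equiv), DMSO/H2O (1:1), 100 °C, Ar; then aq. HCl
Reagents that add atoms: potassium hydroxide, [K+].[OH-]
Why: Ullmann-type copper-catalysed hydroxylation of the aryl iodide by hydroxide (the ligand-accelerated form of the classical 5-iodovanillin to 5-hydroxyvanillin reaction) forms the aryl C–O bond, and the same hydroxide saponifies the methyl ester.

**Step 4**
Reactants: 4 2-(3-hydroxy-4,5-dimethoxyphenyl)acetic acid; 5 4-methoxybenzene-1,3-diol (4-methoxyresorcinol)
Product: 8 7-hydroxy-3-(3-hydroxy-4,5-dimethoxyphenyl)-6-methoxy-4H-chromen-4-one, via deoxybenzoin 6 (not isolated), via enaminone 7 (not isolated)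
Conditions: BF3·OEt2 (as solvent), 85 °C, 2 h; then DMF, MeSO2Cl, 75 °C, 2 h; then H2O
Reagents that add atoms: N,N-dimethylformamide, CN(C)C=O
Why: Boron trifluoride-mediated Friedel–Crafts (Nencki-type) acylation of 5 at C6 (ortho to one OH, para to the other) gives the chelated deoxybenzoin 6, whose activated methylene is formylated by the DMF/MeSO2Cl Vilsmeier-type iminium reagent to enaminone 7; addition–elimination by the ortho-phenol oxygen (oxa-Michael, loss of dimethylamine) then forms the O1–C2 bond and closes ring C (one-pot deoxybenzoin isoflavone synthesis).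

**Step 5**
Reactants: 8 7-hydroxy-3-(3-hydroxy-4,5-dimethoxyphenyl)-6-methoxy-4H-chromen-4-one
Product: 11 7,8-dihydroxy-3-(3-hydroxy-4,5-dimethoxyphenyl)-6-methoxy-4H-chromen-4-one, via peroxyester 9 (not isolated), via catechol monobenzoate 10 (not isolated)
Conditions: KOtBu (1.0 equiv), DMF/MeCN, −20 °C; (PhCO2)2 (1.05 equiv), −20 to 0 °C, Ar; then HCl/MeOH, 45 °C
Reagents that add atoms: dibenzoyl peroxide, O=C(OOC(=O)c1ccccc1)c1ccccc1
Why: Proposed new method: pKa-gated ortho-acyloxylation of a hydroxychromone, in which one equivalent of base ionises only the 7-OH (a vinylogous carboxylic acid, pKa about 7, against about 10 for the ring B phenol), the 7-phenoxide attacks the O–O bond of dibenzoyl peroxide to give peroxyester 9, a [3,3] acyloxy shift delivers oxygen to C8 (the only free ortho carbon, since C6 carries OMe, and the most nucleophilic carbon of ring A), tautomerisation gives catechol monobenzoate 10 and acid methanolysis in the same pot frees the catechol without exposing it to base, while the neutral ring B phenol reacts with the peroxide only slowly at this temperature; the closest known reaction type is the ortho-benzoyloxylation of simple phenols by diacyl peroxides to catechol monobenzoates, which has not been shown on hydroxychromones or as a pKa-controlled choice between two phenols in one molecule.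

**Compound list**
1 | 2-(4-hydroxy-3-methoxyphenyl)acetic acid (homovanillic acid) | COc1cc(CC(=O)O)ccc1O | starting material
2 | 2-(4-hydroxy-3-iodo-5-methoxyphenyl)acetic acid | COc1cc(CC(=O)O)cc(I)c1O | intermediate
3 | methyl 2-(3-iodo-4,5-dimethoxyphenyl)acetate | COC(=O)Cc1cc(I)c(OC)c(OC)c1 | intermediate
4 | 2-(3-hydroxy-4,5-dimethoxyphenyl)acetic acid | OC(=O)Cc1cc(O)c(OC)c(OC)c1 | intermediate
5 | 4-methoxybenzene-1,3-diol (4-methoxyresorcinol) | COc1ccc(O)cc1O | starting material
6 | 1-(2,4-dihydroxy-5-methoxyphenyl)-2-(3-hydroxy-4,5-dimethoxyphenyl)ethan-1-one (deoxybenzoin; not isolated) | COc1cc(C(=O)Cc2cc(O)c(OC)c(OC)c2)c(O)cc1O | intermediate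
7 | (2E)-3-(dimethylamino)-1-(2,4-dihydroxy-5-methoxyphenyl)-2-(3-hydroxy-4,5-dimethoxyphenyl)prop-2-en-1-one (enaminone; not isolated) | CN(C)/C=C(\c1cc(O)c(OC)c(OC)c1)C(=O)c1cc(OC)c(O)cc1O | intermediate
8 | 7-hydroxy-3-(3-hydroxy-4,5-dimethoxyphenyl)-6-methoxy-4H-chromen-4-one | COc1cc2c(=O)c(-c3cc(O)c(OC)c(OC)c3)coc2cc1O | intermediate
9 | 3-(3-hydroxy-4,5-dimethoxyphenyl)-6-methoxy-4-oxo-4H-chromen-7-yl benzenecarboperoxoate (peroxyester; not isolated) | COc1cc2c(=O)c(-c3cc(O)c(OC)c(OC)c3)coc2cc1OOC(=O)c4ccccc4 | intermediate
10 | 7-hydroxy-3-(3-hydroxy-4,5-dimethoxyphenyl)-6-methoxy-4-oxo-4H-chromen-8-yl benzoate (catechol monobenzoate; not isolated) | COc1cc2c(=O)c(-c3cc(O)c(OC)c(OC)c3)coc2c(OC(=O)c4ccccc4)c1O | intermediate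
11 | 7,8-dihydroxy-3-(3-hydroxy-4,5-dimethoxyphenyl)-6-methoxy-4H-chromen-4-one | COc1cc2c(=O)c(-c3cc(O)c(OC)c(OC)c3)coc2c(O)c1O | target

**Step count**
Total step count: 5. Longest linear sequence: 5 steps (1 → 2 → 3 → 4 → 8 → 11); 5 is bought and enters in step 4.

**Three steps most likely to fail**

The ortho-oxygenation of 8 to 11 (step 5, the proposed new step) is the most uncertain. The small equilibrium share of ring B phenoxide could be benzoyloxylated, the 7-phenoxide could be O-benzoylated at the peroxide carbonyl instead of attacking O–O, and the product catechol could be over-oxidised. The fallback uses known chemistry only and sets out from 4, leaving 8 aside. Commercial 2,3-dihydroxy-4-methoxybenzaldehyde F1 is converted by Dakin oxidation (H2O2, aq. NaOH, 0 °C, Ar; then HCl) into 4-methoxybenzene-1,2,3-triol F2. F2 and 4 are joined in BF3·OEt2 at 85 °C to the deoxybenzoin 1-(2,3,4-trihydroxy-5-methoxyphenyl)-2-(3-hydroxy-4,5-dimethoxyphenyl)ethan-1-one F3. This is closed in the same pot with DMF/MeSO2Cl through the enaminone (2E)-3-(dimethylamino)-2-(3-hydroxy-4,5-dimethoxyphenyl)-1-(2,3,4-trihydroxy-5-methoxyphenyl)prop-2-en-1-one F4, and the route is rejoined at 11. The 8-oxygen is then carried in from the start, so no late C–H oxygenation is needed, and the count stays at 5 steps.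

The one-pot acylation and ring closure of 4 and 5 to 8 (step 4) may suffer in its Vilsmeier-type stage: the electron-rich ring B carries a free phenol and could be formylated or O-sulfonylated, and some acylation of 5 at C2 is possible. The fallback sets out from 4 and 5 and gives up the one-pot Lewis-acid closure. Deoxybenzoin 6 is isolated after the BF3·OEt2 acylation (aqueous work-up, crystallisation). Ring C is then formed in a separate, neutral operation with N,N-dimethylformamide dimethyl acetal (THF, 65 °C) through 7, and the route is rejoined at 8. This fallback makes no compound outside the list (F0).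

The copper-catalysed hydroxylation of 3 to 4 (step 3) uses an iodide flanked by a methoxy group, and protodeiodination or benzylic oxidation of the arylacetate in hot alkali can compete. The fallback sets out from 3 and replaces direct C–O coupling by a C–B bond followed by oxidation. Miyaura borylation (B2pin2, Pd(dppf)Cl2, KOAc, dioxane, 90 °C) gives methyl 2-[3,4-dimethoxy-5-(4,4,5,5-tetramethyl-1,3,2-dioxaborolan-2-yl)phenyl]acetate F5. Treatment with H2O2/aq. NaOH (C–B oxidation and saponification in one operation), then HCl, rejoins the route at 4.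

**Further compounds**
F1 | step 5 | 2,3-dihydroxy-4-methoxybenzaldehyde (bought starting material of the fallback) | COc1ccc(C=O)c(O)c1O
F2 | step 5 | 4-methoxybenzene-1,2,3-triol | COc1ccc(O)c(O)c1O
F3 | step 5 | 1-(2,3,4-trihydroxy-5-methoxyphenyl)-2-(3-hydroxy-4,5-dimethoxyphenyl)ethan-1-one | COc1cc(C(=O)Cc2cc(O)c(OC)c(OC)c2)c(O)c(O)c1O
F4 | step 5 | (2E)-3-(dimethylamino)-2-(3-hydroxy-4,5-dimethoxyphenyl)-1-(2,3,4-trihydroxy-5-methoxyphenyl)prop-2-en-1-one | CN(C)/C=C(\c1cc(O)c(OC)c(OC)c1)C(=O)c1cc(OC)c(O)c(O)c1O
F0 | step 4 | none | none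
F5 | step 3 | methyl 2-[3,4-dimethoxy-5-(4,4,5,5-tetramethyl-1,3,2-dioxaborolan-2-yl)phenyl]acetate | COC(=O)Cc1cc(B2OC(C)(C)C(C)(C)O2)c(OC)c(OC)c1
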